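## Structural features

The target is a labdane: a trans-fused decalin (ring A = C1–C5, C10; ring B = C5–C10) with a gem-dimethyl group at C4, an angular methyl on the quaternary carbon C10, and a (2E)-3-methylpenta-2,4-dienyl chain on C9. Five stereocentres (C6, C5, C10, C9, C8) are contiguous around ring B. C5–H is α and C10–CH3 is β; the C9 chain, the C6 oxygen and the C8 oxygen are all equatorial, and the C8 methyl is axial, syn to the C10 methyl. The two oxygens are 1,3-syn, but only the secondary one at C6 is acylated, as an angelate; the C8 oxygen is a free tertiary alcohol. The fragile groups are the angelate (Z to E isomerisation to the tiglate, conjugate addition), the terminal 1,3-diene (acid, hydrogenation, electrophilic oxidants), and the tertiary C8 alcohol, which under acid can dehydrate or add to the diene to give the 8,13-ether. The real difficulty is the quaternary C10 held trans to C5 between the congested C4 and C9, together with three correctly oriented ring-B substituents; the C6 carbinol sits between two carbons that each have a quaternary neighbour, so substrate control there is unreliable. The key step uses the fact that in ring A the adjacent carbons C10 and C5 carry exocyclic carbons C9 and C6 that are trans. These map onto the formyl and ester carbons of an (E)-enal ester whose α-methyl becomes the C10 methyl, while C1–C4 come from a 1-amino-3-silyloxydiene whose oxygen at C3 later directs the C4 gem-dimethylation.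

## Logic of the disconnections

**C6–O acyl bond.** 40 is cut to 37 and 38. The angelate is the most isomerisation-prone group and goes on last. This leaves a diol in which only the secondary hydroxyl can be acylated. The forward step must keep the Z geometry and must not be acidic.

**C14=C15, then C12=C13.** 37 comes from 36 by desilylation; 36 is cut at C14=C15 to 33 and 34, and 33 at C12=C13 to 31 and 32. A stabilised ylide on an unhindered aldehyde gives the E-trisubstituted alkene, and a methylenation completes the diene. This removes the whole diene and leads back to a C12 aldehyde. Both hydroxyls must be silylated so that no lactol or oxa-Michael closure from O8 can interfere.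

**C12 oxidation level and O8 protection.** 31 is traced through 30 to 29 by partial reduction of the ester and silylation of the tertiary alcohol. The demand is a reduction that stops at the aldehyde.

**C8–C9 (ring B).** 29 is cut to 28. One bond formation closes ring B and sets C8 and C9 together, with O8 and C11 trans-diequatorial. The bicycle becomes a monocycle that holds only C5, C6 and C10. The forward step needs a chair transition state with the metal-bound oxygen equatorial, and a C6 substituent that cannot chelate.

**C6–C7.** 28 comes from 26 by cleaving a 1,1-disubstituted alkene to the methyl ketone; 26 comes from 25, which is cut at C6–C7 to 21 and 22. This brings in C7, C8 and C17 as one unit. The demand is reagent-controlled face selection at the C6 aldehyde, and an alkene cleavage that spares the enoate.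

**C9=C11.** 21 comes from 20 by oxidation, and 20 is cut at C9=C11 to 18 and 19. The two-carbon acceptor arm is added only after C6 has been reduced, so the two ester carbons never have to be told apart. The olefination must work on a lactol.

**Ring A adjustments.** 18 is traced to 16 (reduction at C6, unmasking of C9), 16 to 15 and 14 (removal of the C3 oxygen), 14 to 13, and 13 to 10 and 11 (C4–C18 and C4–C19, both methyl groups from 11). 10 goes back through 9 to 7. The C3 carbonyl is kept exactly as long as it is needed: in the enone only C4 can be enolised, so the double methylation is regiospecific. The forward steps must tolerate the ester and the masked aldehyde.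

**C1–C10 and C4–C5 (ring A).** 7 is cut to 5 and 6. One cycloaddition makes ring A, the quaternary C10 and the C5/C10 trans relation. The demand is catalyst-controlled enantioface selection and formyl-directed regiochemistry.

**Diene.** 5 is traced through 4 and 3 to 1 and 2 by O-silylation, N-acylation and amine exchange.

## Other disconnections considered

Alternative 1: The cut is at C5–C10 and C8–C9. A chiral oxazaborolidinium Lewis acid would activate the open-chain trienal A1 for an intramolecular [4+2] reaction: the C9=C10 enal is the dienophile, the 2-silyloxydiene C5=C6–C7=C8 is the diene, and C1–C4 is the tether, so that rings A and B would form together and give A2.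
- In its favour: both rings and four stereocentres (C5, C8, C9, C10) arise in one step from a chain. The C6 oxygen, the C8 methyl and C11 are already in place, and no ring-A deoxygenation is needed. On convergence it is better than the chosen plan.
- Against it here: the C5–C10 bond joins a carbon next to the quaternary C4 to a carbon that becomes quaternary. The β,β-disubstituted enal is a weak partner for this catalyst class, whose good cases are α-substituted enals. The silyl enol ether diene is acid-labile. A2 also lacks the C8 oxygen and C12, and its C6 ketone would have to be reduced against the kinetic preference for the axial alcohol.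
- Comparison: both plans rest on a Lewis-acid-catalysed asymmetric [4+2] reaction of an enal, so they are equal in mechanism type. The chosen intermolecular version has close precedent for quaternary carbons, whereas the intramolecular one needs an extension of scope. The shorter path to the decalin is likely to be used up by C8 hydroxylation, one-carbon homologation and C6 correction.

Alternative 2: The cut is at C9–C10. An iron hydride generated from Fe(acac)3 and PhSiH3 would deliver a hydrogen atom to C1 of the cyclohexene A3; the resulting tertiary radical at C10 would then close 6-exo onto the enoate carbon C9 and give A4.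
- In its favour: ring A with its gem-dimethyl group and C5 comes from an α-cyclogeranyl unit, so no ring-A redox work is needed; here it is better than the chosen plan. The conditions are mild and tolerate a free tertiary alcohol. A4 is the same kind of compound as 29, so the endgame is equal.
- Against it here: C5, C6 and C8 must all be set on an open chain before ring closure, including the tertiary C8 carbinol 1,3 to C6. The enantioenriched ring-A aldehyde needed for A3 is configurationally labile. The ring fusion and C9 are both decided in a radical step in which a tertiary radical attacks a β-carbon attached to a fully substituted carbinol carbon.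
- Comparison: both close ring B by a 6-exo radical addition to the same enoate carbon, so the mechanism type is equal. In the chosen plan the quaternary C10 is already secured by the cycloaddition and the radical is a ketyl that sets C8 and C9 in a chair. Step economy could favour the alternative if A3 were short to make.

Alternative 3: The cut is at C7–C8, seen through the α-hydroxy ketone retron C8(OH)–C9(=O). In the tertiary α-ketol A5, whose ring B is still five-membered, C7 would shift from C9 to the carbonyl carbon of the acetyl group (C8), so that the ring grows to six members and the ketone ends up at C9, giving A6.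
- In its favour: the shift is stereospecific, so the C8 configuration is relayed from C9. It is driven by relief of trans-hydrindane strain, and it makes the hindered tertiary carbinol without an organometallic addition. In stereospecificity at C8 it is better than the chosen plan.
- Against it here: C10 can migrate in competition with C7. A5 is itself a trans-hydrindane with four stereocentres. A6 has a C9 ketone flanked by two fully substituted carbons, so attaching the side chain and setting C9–H would be hard.
- Comparison: it is equal to the chosen plan in delivering ring B with both oxygens in place. The mechanism is a thermodynamically controlled 1,2-shift rather than a kinetically controlled radical addition. Step economy is worse, because the precursor and the C9 elaboration are both long.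

Key step: step 4

**Remarks on the chemistry (assumptions)**
- The diene nitrogen carries benzyl and methoxycarbonyl instead of two alkyl groups. The carbamate lowers the uncatalysed rate and the Lewis basicity, which the salen–chromium catalysis needs; the diene skeleton and the bonds formed are unchanged.
- "salen" is the dianion of N,N′-bis(3,5-di-tert-butylsalicylidene)cyclohexane-1,2-diamine. The active catalyst is the hexafluoroantimonate made from (salen)CrCl and AgSbF6. The (R,R) antipode is written; if the sense of induction with 6 is the opposite, the equally available (S,S) antipode is used.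
- Positions are named by labdane numbering (C1–C20) throughout, also in monocyclic intermediates.

## Route

**Step 1**
Reactants: 1 (3E)-4-methoxybut-3-en-2-one; 2 benzylamine
Product: 3 (3Z)-4-(benzylamino)but-3-en-2-one
Conditions: CH2Cl2, rt
Reagents that add atoms: none
Why: Addition–elimination (amine exchange) on a vinylogous ester; the secondary vinylogous amide is held Z by an N–H···O hydrogen bond.

**Step 2**
Reactants: 3 (3Z)-4-(benzylamino)but-3-en-2-one
Product: 4 methyl benzyl[(1E)-3-oxobut-1-en-1-yl]carbamate
Conditions: NaN(SiMe3)2, THF, −78 °C; ClCO2Me, −78 °C → rt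
Reagents that add atoms: methyl chloroformate, COC(=O)Cl
Why: N-acylation of the delocalised vinylogous amide anion; without the hydrogen bond the product relaxes to the E vinylogous imide.

**Step 3**
Reactants: 4 methyl benzyl[(1E)-3-oxobut-1-en-1-yl]carbamate
Product: 5 methyl benzyl[(1E)-3-{[tert-butyl(dimethyl)silyl]oxy}buta-1,3-dien-1-yl]carbamate
Conditions: KN(SiMe3)2, THF, −78 °C; tBuMe2SiCl, −78 °C → rt
Reagents that add atoms: tert-butyldimethylsilyl chloride, CC(C)(C)[Si](C)(C)Cl
Why: Kinetic deprotonation of the methyl ketone and O-silylation of the enolate give the 1-(acylamino)-3-silyloxydiene.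

**Step 4**
Reactants: 5 methyl benzyl[(1E)-3-{[tert-butyl(dimethyl)silyl]oxy}buta-1,3-dien-1-yl]carbamate; 6 ethyl (2E)-3-methyl-4-oxobut-2-enoate
Product: 7 ethyl (1S,5S,6R)-5-[benzyl(methoxycarbonyl)amino]-3-{[tert-butyl(dimethyl)silyl]oxy}-6-formyl-6-methylcyclohex-3-ene-1-carboxylate
Conditions: [(R,R)-salen]CrSbF6 (5 mol %, from [(R,R)-salen]CrCl and AgSbF6), 4 Å MS, CH2Cl2, −40 °C
Reagents that add atoms: none
Why: The cationic trivalent-chromium centre binds the formyl oxygen of 6, lowers the LUMO and makes the ester-bearing β-carbon (C5) the electrophilic terminus; the CH2 terminus of 5 (C4), activated by both the silyloxy and the acylamino group, bonds there first and the nitrogen-bearing terminus (C1) closes onto the α-carbon (C10) in a concerted, strongly asynchronous [4+2] cycloaddition. The closest known reaction type is the salen–chromium-catalysed Diels–Alder reaction of 1-(acylamino)-3-silyloxybutadienes with α-substituted acroleins, which builds quaternary carbons α to the formyl group; here the enal only carries an extra β-ester. Ring A is closed by the intermolecular cycloaddition itself, with both new bonds (C4–C5 and C1–C10) formed suprafacially on diene and dienophile. C10 and C5 are set together: their absolute sense comes from the enal face left open by the chiral salen ligand, and their trans relation (formyl carbon C9 against ester carbon C6) is copied from the E geometry of 6. The C1 stereocentre follows from endo approach of the catalyst-bound formyl group and is destroyed in step 5, so it needs no control. The step needs formyl-directed regioselectivity, which the stronger, catalyst-activated acceptor secures, and enantioface selectivity, which requires a slow uncatalysed pathway; that is why the nitrogen is a carbamate and the temperature is −40 °C.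

**Step 5**
Reactants: 7 ethyl (1S,5S,6R)-5-[benzyl(methoxycarbonyl)amino]-3-{[tert-butyl(dimethyl)silyl]oxy}-6-formyl-6-methylcyclohex-3-ene-1-carboxylate
Product: 9 ethyl (1S,2S)-2-formyl-2-methyl-5-oxocyclohex-3-ene-1-carboxylate, via β-carbamoyl ketone 8 (not isolated)
Conditions: 48% aq. HF, MeCN, 0 °C → rt
Reagents that add atoms: none
Why: Protodesilylation of the silyl enol ether gives the C3 ketone; acid-mediated β-elimination of the carbamate through the enol then gives the C1=C2 enone. C5 and C10 are not touched.

**Step 6**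
Reactants: 9 ethyl (1S,2S)-2-formyl-2-methyl-5-oxocyclohex-3-ene-1-carboxylate
Product: 10 ethyl (1S,2S)-2-(1,3-dioxolan-2-yl)-2-methyl-5-oxocyclohex-3-ene-1-carboxylate
Conditions: (Me3SiOCH2)2, Me3SiOTf (5 mol %), CH2Cl2, −78 → −20 °C
Reagents that add atoms: 1,2-bis(trimethylsilyloxy)ethane, C[Si](C)(C)OCCO[Si](C)(C)C
Why: Noyori acetalisation. At low temperature the aldehyde reacts and the conjugated ketone does not; this masks the non-enolisable, retro-Claisen-prone formyl group before any base is used.

**Step 7**
Reactants: 10 ethyl (1S,2S)-2-(1,3-dioxolan-2-yl)-2-methyl-5-oxocyclohex-3-ene-1-carboxylate; 11 iodomethane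
Product: 13 ethyl (1R,2S)-2-(1,3-dioxolan-2-yl)-2,6,6-trimethyl-5-oxocyclohex-3-ene-1-carboxylate, via monomethyl enone 12 (not isolated)
Conditions: LiN(iPr)2 (1.1 equiv), THF, −78 °C; MeI (1.1 equiv), −78 → 0 °C; LiN(iPr)2 (1.3 equiv), −78 °C; MeI (3 equiv), DMPU, −78 → 0 °C
Reagents that add atoms: iodomethane, CI
Why: Two successive kinetic enolate alkylations in one flask: 11 delivers the first methyl group to give 12, and a second portion of the same reagent, added after renewed deprotonation, delivers the second. The enone can enolise only at C4 (C2 is vinylic, C10 is quaternary), and the more acidic ketone α-position is deprotonated ahead of the hindered ester α-hydrogen at C5, so both methyl groups go to C4 and C5 is not epimerised.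

**Step 8**
Reactants: 13 ethyl (1R,2S)-2-(1,3-dioxolan-2-yl)-2,6,6-trimethyl-5-oxocyclohex-3-ene-1-carboxylate
Product: 14 ethyl (1R,6S)-6-(1,3-dioxolan-2-yl)-2,2,6-trimethyl-3-oxocyclohexane-1-carboxylate
Conditions: H2 (1 atm), 10% Pd/C, EtOAc, rt
Reagents that add atoms: none
Why: Catalytic hydrogenation of the disubstituted enone double bond; ketone, ester and acetal are inert.

**Step 9**
Reactants: 14 ethyl (1R,6S)-6-(1,3-dioxolan-2-yl)-2,2,6-trimethyl-3-oxocyclohexane-1-carboxylate
Product: 15 ethyl (1S,6S)-6-(1,3-dioxolan-2-yl)-2,2,6-trimethyl-3-{[(trifluoromethyl)sulfonyl]oxy}cyclohex-3-ene-1-carboxylate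
Conditions: KN(SiMe3)2, THF, −78 °C; PhNTf2, −78 → 0 °C
Reagents that add atoms: N-phenylbis(trifluoromethanesulfonimide), O=S(=O)(N(c1ccccc1)S(=O)(=O)C(F)(F)F)C(F)(F)F
Why: Enol triflate formation. With C4 quaternary the ketone can enolise only towards C2, so a single vinyl triflate forms.

**Step 10**
Reactants: 15 ethyl (1S,6S)-6-(1,3-dioxolan-2-yl)-2,2,6-trimethyl-3-{[(trifluoromethyl)sulfonyl]oxy}cyclohex-3-ene-1-carboxylate
Product: 16 ethyl (1S,2S)-2-(1,3-dioxolan-2-yl)-2,6,6-trimethylcyclohexane-1-carboxylate
Conditions: H2 (1–3 atm), PtO2, NaHCO3, EtOAc, rt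
Reagents that add atoms: none
Why: Hydrogenolysis of the vinyl C–O bond and hydrogenation of the resulting alkene remove the C3 oxygen under non-basic, non-nucleophilic conditions that spare the ester and the acetal. The bicarbonate takes up the triflic acid.

**Step 11**
Reactants: 16 ethyl (1S,2S)-2-(1,3-dioxolan-2-yl)-2,6,6-trimethylcyclohexane-1-carboxylate
Product: 18 (3aS,7aS)-4,4,7a-trimethyloctahydro-2-benzofuran-1-ol (both epimers at the hemiacetal carbon C9), via hydroxy acetal 17 (not isolated)
Conditions: LiAlH4, THF, 0 → 50 °C; then 1 M aq. HCl, THF, rt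
Reagents that add atoms: water, O
Why: Hydride reduction of the hindered ester to the C6 primary alcohol. In aqueous acid the neighbouring hydroxyl assists opening of the dioxolane, and the C9 aldehyde is trapped as the five-membered lactol.

**Step 12**
Reactants: 18 (3aS,7aS)-4,4,7a-trimethyloctahydro-2-benzofuran-1-ol; 19 methyl (triphenyl-λ5-phosphanylidene)acetate
Product: 20 methyl (2E)-3-[(1R,2S)-2-(hydroxymethyl)-1,3,3-trimethylcyclohexyl]prop-2-enoate
Conditions: PhCO2H (cat.), toluene, 100 °C
Reagents that add atoms: none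
Why: Wittig olefination of the open hydroxy-aldehyde form of the lactol. The stabilised ylide gives the E enoate (C9=C11), and the neopentyl β-carbon C9 slows oxa-Michael return of the C6 hydroxyl.

**Step 13**
Reactants: 20 methyl (2E)-3-[(1R,2S)-2-(hydroxymethyl)-1,3,3-trimethylcyclohexyl]prop-2-enoate
Product: 21 methyl (2E)-3-[(1R,2S)-2-formyl-1,3,3-trimethylcyclohexyl]prop-2-enoate
Conditions: Dess–Martin periodinane, CH2Cl2, 0 °C → rt
Reagents that add atoms: none
Why: Mild, neutral oxidation of the primary alcohol to the C6 aldehyde without enolisation at C5.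

**Step 14**
Reactants: 21 methyl (2E)-3-[(1R,2S)-2-formyl-1,3,3-trimethylcyclohexyl]prop-2-enoate; 22 (2-methylprop-2-en-1-yl)magnesium chloride
Product: 25 methyl (2E)-3-{(1R,2S)-2-[(1S)-1-hydroxy-3-methylbut-3-en-1-yl]-1,3,3-trimethylcyclohexyl}prop-2-enoate, via methallylborane 23 (not isolated), via borinate 24 (not isolated)
Conditions: (−)-Ipc2BOMe, 22, Et2O, −78 °C → rt; then 21, −78 °C → rt; NaBO3·4H2O, THF–H2O, rt
Reagents that add atoms: none
Why: Brown methallylboration through a closed six-membered transition state. The isopinocampheyl groups of the reagent derived from (+)-α-pinene select the aldehyde face that gives the 6S carbinol (the 6α-oxygen). Reagent control is used because the aldehyde is flanked by two carbons with quaternary neighbours and offers no reliable substrate bias; the enoate is inert to the allylborane.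

**Step 15**
Reactants: 25 methyl (2E)-3-{(1R,2S)-2-[(1S)-1-hydroxy-3-methylbut-3-en-1-yl]-1,3,3-trimethylcyclohexyl}prop-2-enoate
Product: 26 methyl (2E)-3-[(1R,2S)-2-{(1S)-1-[(tert-butyldimethylsilyl)oxy]-3-methylbut-3-en-1-yl}-1,3,3-trimethylcyclohexyl]prop-2-enoate
Conditions: tBuMe2SiOTf, 2,6-lutidine, CH2Cl2, −78 → 0 °C
Reagents that add atoms: tert-butyldimethylsilyl trifluoromethanesulfonate, CC(C)(C)[Si](C)(C)OS(=O)(=O)C(F)(F)F
Why: Silylation of the hindered secondary alcohol with the reactive silyl triflate. The bulky non-chelating ether keeps O6 out of the samarium coordination sphere in step 17.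

**Step 16**
Reactants: 26 methyl (2E)-3-[(1R,2S)-2-{(1S)-1-[(tert-butyldimethylsilyl)oxy]-3-methylbut-3-en-1-yl}-1,3,3-trimethylcyclohexyl]prop-2-enoate
Product: 28 methyl (2E)-3-[(1R,2S)-2-{(1S)-1-[(tert-butyldimethylsilyl)oxy]-3-oxobutyl}-1,3,3-trimethylcyclohexyl]prop-2-enoate, via ozonide 27 (not isolated)
Conditions: O3, CH2Cl2, −78 °C (Sudan Red 7B end point); PPh3, −78 °C → rt
Reagents that add atoms: ozone, [O-][O+]=O
Why: Ozonolysis with reductive work-up. The electron-rich 1,1-disubstituted alkene reacts far faster than the electron-poor enoate, which unmasks the C8 methyl ketone.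

**Step 17**
Reactants: 28 methyl (2E)-3-[(1R,2S)-2-{(1S)-1-[(tert-butyldimethylsilyl)oxy]-3-oxobutyl}-1,3,3-trimethylcyclohexyl]prop-2-enoate
Product: 29 methyl 6α-[(tert-butyldimethylsilyl)oxy]-8α-hydroxy-13,14,15,16-tetranorlabdan-12-oate
Conditions: SmI2 (2.5 equiv), HMPA, tBuOH (2 equiv), THF, −78 °C → 0 °C
Reagents that add atoms: none
Why: Ketyl–olefin cyclisation: SmI2 reduces the C8 ketone to the ketyl, which adds 6-exo-trig to the enoate β-carbon C9; a second electron and tBuOH give the saturated ester. In the chair transition state the solvated samarium-bound oxygen is equatorial (methyl axial, so 8α-OH) and the acrylate arm is equatorial and anti to that oxygen (so 9α-H), with the C6 silyl ether equatorial.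

**Step 18**
Reactants: 29 methyl 6α-[(tert-butyldimethylsilyl)oxy]-8α-hydroxy-13,14,15,16-tetranorlabdan-12-oate
Product: 30 methyl 6α-[(tert-butyldimethylsilyl)oxy]-8α-[(triethylsilyl)oxy]-13,14,15,16-tetranorlabdan-12-oate
Conditions: Et3SiOTf, 2,6-lutidine, CH2Cl2, −78 → 0 °C
Reagents that add atoms: triethylsilyl trifluoromethanesulfonate, CC[Si](CC)(CC)OS(=O)(=O)C(F)(F)F
Why: Silyl triflate silylation of the tertiary alcohol. Capping O8 prevents lactol formation and oxa-Michael closure once C12 becomes an aldehyde and then an enal.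

**Step 19**
Reactants: 30 methyl 6α-[(tert-butyldimethylsilyl)oxy]-8α-[(triethylsilyl)oxy]-13,14,15,16-tetranorlabdan-12-oate
Product: 31 6α-[(tert-butyldimethylsilyl)oxy]-8α-[(triethylsilyl)oxy]-13,14,15,16-tetranorlabdan-12-al
Conditions: iBu2AlH (1.2 equiv), CH2Cl2, −78 °C; MeOH, then aq. KNaC4H4O6
Reagents that add atoms: none
Why: Partial reduction of the methyl ester. The tetrahedral aluminium hemiacetal is stable at −78 °C and collapses to the aldehyde only on work-up.

**Step 20**
Reactants: 31 6α-[(tert-butyldimethylsilyl)oxy]-8α-[(triethylsilyl)oxy]-13,14,15,16-tetranorlabdan-12-al; 32 2-(triphenyl-λ5-phosphanylidene)propanal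
Product: 33 (12E)-6α-[(tert-butyldimethylsilyl)oxy]-8α-[(triethylsilyl)oxy]-15-norlabd-12-en-14-al
Conditions: toluene, 100 °C
Reagents that add atoms: none
Why: Wittig reaction of a formyl-stabilised ylide under thermodynamic control gives the E-trisubstituted enal (C11 trans to C14). The α-methyl enal product is too unreactive to be olefinated again.

**Step 21**
Reactants: 33 (12E)-6α-[(tert-butyldimethylsilyl)oxy]-8α-[(triethylsilyl)oxy]-15-norlabd-12-en-14-al; 34 methyltriphenylphosphonium bromide
Product: 36 (12E)-6α-[(tert-butyldimethylsilyl)oxy]-8α-[(triethylsilyl)oxy]labda-12,14-diene, via methylidene ylide 35 (not isolated)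
Conditions: 34, KN(SiMe3)2, THF, 0 °C; then 33, 0 °C → rt
Reagents that add atoms: none
Why: Wittig methylenation of the enal adds C15 and completes the diene without touching the C12=C13 geometry.

**Step 22**
Reactants: 36 (12E)-6α-[(tert-butyldimethylsilyl)oxy]-8α-[(triethylsilyl)oxy]labda-12,14-diene
Product: 37 (12E)-labda-12,14-diene-6α,8α-diol
Conditions: Bu4NF, THF, rt → 50 °C
Reagents that add atoms: none
Why: Fluoride cleaves both silyl ethers under non-acidic conditions, so the tertiary alcohol cannot add to the diene or dehydrate.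

**Step 23**
Reactants: 37 (12E)-labda-12,14-diene-6α,8α-diol; 38 angelic acid
Product: 40 (12E)-8α-hydroxylabda-12,14-dien-6α-yl (2Z)-2-methylbut-2-enoate, via mixed anhydride 39 (not isolated)
Conditions: 38, 2,4,6-Cl3C6H2COCl, Et3N, toluene, rt; then 37, 80 °C
Reagents that add atoms: none
Why: Yamaguchi-type esterification through the mixed anhydride, run without a nucleophilic catalyst so that the Z enoate is not isomerised. Only the secondary C6 hydroxyl is acylated; the tertiary C8 hydroxyl is too hindered.

## Compound list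

1 | (3E)-4-methoxybut-3-en-2-one | CO/C=C/C(C)=O | starting material
2 | benzylamine | NCc1ccccc1 | starting material
3 | (3Z)-4-(benzylamino)but-3-en-2-one | CC(=O)/C=C\NCc1ccccc1 | intermediate
4 | methyl benzyl[(1E)-3-oxobut-1-en-1-yl]carbamate | CC(=O)/C=C/N(Cc1ccccc1)C(=O)OC | intermediate
5 | methyl benzyl[(1E)-3-{[tert-butyl(dimethyl)silyl]oxy}buta-1,3-dien-1-yl]carbamate | C=C(O[Si](C)(C)C(C)(C)C)/C=C/N(Cc1ccccc1)C(=O)OC | intermediate
6 | ethyl (2E)-3-methyl-4-oxobut-2-enoate | CCOC(=O)/C=C(\C)C=O | starting material
7 | ethyl (1S,5S,6R)-5-[benzyl(methoxycarbonyl)amino]-3-{[tert-butyl(dimethyl)silyl]oxy}-6-formyl-6-methylcyclohex-3-ene-1-carboxylate | CCOC(=O)[C@H]1CC(O[Si](C)(C)C(C)(C)C)=C[C@H](N(Cc2ccccc2)C(=O)OC)[C@]1(C)C=O | intermediate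
8 | ethyl (1S,2R,3S)-3-[benzyl(methoxycarbonyl)amino]-2-formyl-2-methyl-5-oxocyclohexane-1-carboxylate | CCOC(=O)[C@H]1CC(=O)C[C@H](N(Cc2ccccc2)C(=O)OC)[C@]1(C)C=O | intermediate (not isolated)
9 | ethyl (1S,2S)-2-formyl-2-methyl-5-oxocyclohex-3-ene-1-carboxylate | CCOC(=O)[C@H]1CC(=O)C=C[C@]1(C)C=O | intermediate
10 | ethyl (1S,2S)-2-(1,3-dioxolan-2-yl)-2-methyl-5-oxocyclohex-3-ene-1-carboxylate | CCOC(=O)[C@H]1CC(=O)C=C[C@]1(C)C2OCCO2 | intermediate
11 | iodomethane | CI | starting material
12 | ethyl (1S,2S)-2-(1,3-dioxolan-2-yl)-2,6-dimethyl-5-oxocyclohex-3-ene-1-carboxylate (either epimer at the methylated carbon C4 of the labdane numbering) | CCOC(=O)[C@H]1C(C)C(=O)C=C[C@]1(C)C2OCCO2 | intermediate (not isolated)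
13 | ethyl (1R,2S)-2-(1,3-dioxolan-2-yl)-2,6,6-trimethyl-5-oxocyclohex-3-ene-1-carboxylate | CCOC(=O)[C@H]1C(C)(C)C(=O)C=C[C@]1(C)C2OCCO2 | intermediate
14 | ethyl (1R,6S)-6-(1,3-dioxolan-2-yl)-2,2,6-trimethyl-3-oxocyclohexane-1-carboxylate | CCOC(=O)[C@H]1C(C)(C)C(=O)CC[C@]1(C)C2OCCO2 | intermediate
15 | ethyl (1S,6S)-6-(1,3-dioxolan-2-yl)-2,2,6-trimethyl-3-{[(trifluoromethyl)sulfonyl]oxy}cyclohex-3-ene-1-carboxylate | CCOC(=O)[C@H]1C(C)(C)C(OS(=O)(=O)C(F)(F)F)=CC[C@]1(C)C2OCCO2 | intermediate
16 | ethyl (1S,2S)-2-(1,3-dioxolan-2-yl)-2,6,6-trimethylcyclohexane-1-carboxylate | CCOC(=O)[C@H]1C(C)(C)CCC[C@]1(C)C2OCCO2 | intermediate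
17 | [(1S,2S)-2-(1,3-dioxolan-2-yl)-2,6,6-trimethylcyclohexyl]methanol | OC[C@H]1C(C)(C)CCC[C@]1(C)C2OCCO2 | intermediate (not isolated)
18 | (3aS,7aS)-4,4,7a-trimethyloctahydro-2-benzofuran-1-ol (both epimers at C1 of the benzofuran) | OC1OC[C@H]2C(C)(C)CCC[C@]12C | intermediate
19 | methyl (triphenyl-λ5-phosphanylidene)acetate | COC(=O)C=P(c1ccccc1)(c1ccccc1)c1ccccc1 | starting material
20 | methyl (2E)-3-[(1R,2S)-2-(hydroxymethyl)-1,3,3-trimethylcyclohexyl]prop-2-enoate | COC(=O)/C=C/[C@@]1(C)CCCC(C)(C)[C@@H]1CO | intermediate
21 | methyl (2E)-3-[(1R,2S)-2-formyl-1,3,3-trimethylcyclohexyl]prop-2-enoate | COC(=O)/C=C/[C@@]1(C)CCCC(C)(C)[C@@H]1C=O | intermediate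
22 | (2-methylprop-2-en-1-yl)magnesium chloride | CC(=C)C[Mg]Cl | starting material
23 | (−)-B-(2-methylprop-2-en-1-yl)diisopinocampheylborane (isopinocampheyl groups from (+)-α-pinene) | CC(=C)CB([C@@H]1C[C@@H]2C[C@@H](C2(C)C)[C@H]1C)[C@@H]1C[C@@H]2C[C@@H](C2(C)C)[C@H]1C | intermediate (not isolated)
24 | diisopinocampheylborinic ester of 25 (boron on the C6 oxygen) | COC(=O)/C=C/[C@@]1(C)CCCC(C)(C)[C@@H]1[C@@H](OB([C@@H]2C[C@@H]3C[C@@H](C3(C)C)[C@H]2C)[C@@H]2C[C@@H]3C[C@@H](C3(C)C)[C@H]2C)CC(C)=C | intermediate (not isolated)
25 | methyl (2E)-3-{(1R,2S)-2-[(1S)-1-hydroxy-3-methylbut-3-en-1-yl]-1,3,3-trimethylcyclohexyl}prop-2-enoate | COC(=O)/C=C/[C@@]1(C)CCCC(C)(C)[C@@H]1[C@@H](O)CC(C)=C | intermediate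
26 | methyl (2E)-3-[(1R,2S)-2-{(1S)-1-[(tert-butyldimethylsilyl)oxy]-3-methylbut-3-en-1-yl}-1,3,3-trimethylcyclohexyl]prop-2-enoate | COC(=O)/C=C/[C@@]1(C)CCCC(C)(C)[C@@H]1[C@@H](O[Si](C)(C)C(C)(C)C)CC(C)=C | intermediate
27 | 1,2,4-trioxolane (secondary ozonide) of 26: the 3-methyl-1,2,4-trioxolan-3-yl ring in place of the isopropenyl group, either configuration at the ring carbon | COC(=O)/C=C/[C@@]1(C)CCCC(C)(C)[C@@H]1[C@@H](O[Si](C)(C)C(C)(C)C)CC1(C)OCOO1 | intermediate (not isolated)
28 | methyl (2E)-3-[(1R,2S)-2-{(1S)-1-[(tert-butyldimethylsilyl)oxy]-3-oxobutyl}-1,3,3-trimethylcyclohexyl]prop-2-enoate | COC(=O)/C=C/[C@@]1(C)CCCC(C)(C)[C@@H]1[C@@H](O[Si](C)(C)C(C)(C)C)CC(C)=O | intermediate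
29 | methyl 6α-[(tert-butyldimethylsilyl)oxy]-8α-hydroxy-13,14,15,16-tetranorlabdan-12-oate | COC(=O)C[C@@H]1[C@@]2(C)CCCC(C)(C)[C@@H]2[C@@H](O[Si](C)(C)C(C)(C)C)C[C@@]1(C)O | intermediate
30 | methyl 6α-[(tert-butyldimethylsilyl)oxy]-8α-[(triethylsilyl)oxy]-13,14,15,16-tetranorlabdan-12-oate | COC(=O)C[C@@H]1[C@@]2(C)CCCC(C)(C)[C@@H]2[C@@H](O[Si](C)(C)C(C)(C)C)C[C@@]1(C)O[Si](CC)(CC)CC | intermediate
31 | 6α-[(tert-butyldimethylsilyl)oxy]-8α-[(triethylsilyl)oxy]-13,14,15,16-tetranorlabdan-12-al | O=CC[C@@H]1[C@@]2(C)CCCC(C)(C)[C@@H]2[C@@H](O[Si](C)(C)C(C)(C)C)C[C@@]1(C)O[Si](CC)(CC)CC | intermediate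
32 | 2-(triphenyl-λ5-phosphanylidene)propanal | CC(C=O)=P(c1ccccc1)(c1ccccc1)c1ccccc1 | starting material
33 | (12E)-6α-[(tert-butyldimethylsilyl)oxy]-8α-[(triethylsilyl)oxy]-15-norlabd-12-en-14-al | O=C/C(C)=C/C[C@@H]1[C@@]2(C)CCCC(C)(C)[C@@H]2[C@@H](O[Si](C)(C)C(C)(C)C)C[C@@]1(C)O[Si](CC)(CC)CC | intermediate
34 | methyltriphenylphosphonium bromide | C[P+](c1ccccc1)(c1ccccc1)c1ccccc1.[Br-] | starting material
35 | methylidenetriphenyl-λ5-phosphane | C=P(c1ccccc1)(c1ccccc1)c1ccccc1 | intermediate (not isolated)
36 | (12E)-6α-[(tert-butyldimethylsilyl)oxy]-8α-[(triethylsilyl)oxy]labda-12,14-diene | C=C/C(C)=C/C[C@@H]1[C@@]2(C)CCCC(C)(C)[C@@H]2[C@@H](O[Si](C)(C)C(C)(C)C)C[C@@]1(C)O[Si](CC)(CC)CC | intermediate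
37 | (12E)-labda-12,14-diene-6α,8α-diol | C=C/C(C)=C/C[C@@H]1[C@@]2(C)CCCC(C)(C)[C@@H]2[C@@H](O)C[C@@]1(C)O | intermediate
38 | angelic acid, (2Z)-2-methylbut-2-enoic acid | C/C=C(/C)C(=O)O | starting material
39 | (2Z)-2-methylbut-2-enoic 2,4,6-trichlorobenzoic anhydride | C/C=C(/C)C(=O)OC(=O)c1c(Cl)cc(Cl)cc1Cl | intermediate (not isolated)
40 | (12E)-8α-hydroxylabda-12,14-dien-6α-yl (2Z)-2-methylbut-2-enoate (CNP0582767.1) | C=C/C(C)=C/C[C@@H]1[C@@]2(C)CCCC(C)(C)[C@@H]2[C@@H](OC(=O)/C(C)=C\C)C[C@@]1(C)O | target

## Step count and least certain steps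

Total step count: 23. Longest linear sequence: 23 steps (1 → 40; the route is linear, and every other numbered starting material is bought).

**Step 4 (key step).** The most likely failure is loss of enantioface selectivity, either through an uncatalysed background cycloaddition (6 is doubly activated) or because the β-ester changes how the enal sits on the catalyst. The fallback replaces catalyst control by auxiliary control. It sets out from 1 and 6 and returns at 9. 1 is condensed with (2S,5S)-2,5-diphenylpyrrolidine to give the vinylogous amide (3E)-4-[(2S,5S)-2,5-diphenylpyrrolidin-1-yl]but-3-en-2-one F1. This is silylated (KN(SiMe3)2, tBuMe2SiCl) to the C2-symmetric diene (2S,5S)-1-[(1E)-3-{[tert-butyl(dimethyl)silyl]oxy}buta-1,3-dien-1-yl]-2,5-diphenylpyrrolidine F2. F2 reacts thermally with 6 (toluene, −20 °C → rt) to give the pyrrolidinyl cycloadduct F3, and aqueous HF in MeCN then gives 9 with release of the pyrrolidine. The antipodal auxiliary is used if the sense is the opposite.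

**Step 14.** The most likely failure is poor facial selectivity, or slow addition, because the bulky chiral borane must approach an aldehyde wedged between two carbons with quaternary neighbours. The fallback sets C6 by ketone reduction instead of C–C bond formation. It sets out from 21 and returns at 25. 22 is added directly to 21 (THF, −78 °C), giving 25 together with its C6 epimer methyl (2E)-3-{(1R,2S)-2-[(1R)-1-hydroxy-3-methylbut-3-en-1-yl]-1,3,3-trimethylcyclohexyl}prop-2-enoate F4. The mixture is oxidised with Dess–Martin periodinane to the ketone methyl (2E)-3-[(1R,2S)-1,3,3-trimethyl-2-(3-methylbut-3-enoyl)cyclohexyl]prop-2-enoate F5. F5 is reduced with (R)-2-methyl-CBS-oxazaborolidine and catecholborane, which distinguishes the very large ring side from the CH2 side, to give 25.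

**Step 17.** The most likely failure is in-flask lactonisation: the tertiary samarium alkoxide at O8 closes onto the C12 ester, which takes material away from 29 and from the silylation in step 18. Wrong facial selectivity is less likely, because the trans-diequatorial chair is strongly preferred. The fallback accepts the lactone. It sets out from 28 and returns at 31. The cyclisation is run as before and warmed until closure is complete, giving the lactone 6α-[(tert-butyldimethylsilyl)oxy]-8α,12-epoxy-13,14,15,16-tetranorlabdan-12-one F6. F6 is opened with MeNH(OMe)·HCl and iPrMgCl to the hydroxy amide N-methoxy-N-methyl-6α-[(tert-butyldimethylsilyl)oxy]-8α-hydroxy-13,14,15,16-tetranorlabdan-12-amide F7. F7 is silylated (Et3SiOTf, 2,6-lutidine) to the 8α-triethylsilyl ether F8, and iBu2AlH reduction of the amide gives 31.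

**Step 12.** The most likely failure is slow olefination of the hindered lactol at the temperature needed, followed by oxa-Michael ring closure of the free C6 hydroxyl onto the new enoate. The fallback changes the order, so that the enoate is made only after C6 is built and protected. It sets out from 17 (isolated by leaving out the acid stage of step 11) and returns at 26. 17 is oxidised (Dess–Martin periodinane) to (1S,2S)-2-(1,3-dioxolan-2-yl)-2,6,6-trimethylcyclohexane-1-carbaldehyde F9. F9 is methallylated with 23 as in step 14 to (1S)-1-[(1S,2S)-2-(1,3-dioxolan-2-yl)-2,6,6-trimethylcyclohexyl]-3-methylbut-3-en-1-ol F10, which is silylated to its tert-butyldimethylsilyl ether F11. The dioxolane is hydrolysed (1 M aq. HCl, THF) to (1S,2S)-2-{(1S)-1-[(tert-butyldimethylsilyl)oxy]-3-methylbut-3-en-1-yl}-1,3,3-trimethylcyclohexane-1-carbaldehyde F12, and Wittig reaction with 19 gives 26.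

**Step 23.** The most likely failure is Z to E isomerisation of the angeloyl unit to the tiglate during a slow acylation of the hindered 6α-hydroxyl. The fallback builds the Z double bond on the ester instead of transferring it. It sets out from 37 and returns at 40. 37 is esterified at O6 with 2-[bis(2,2,2-trifluoroethoxy)phosphoryl]propanoic acid (DCC, DMAP) to give the phosphonate ester (12E)-8α-hydroxylabda-12,14-dien-6α-yl 2-[bis(2,2,2-trifluoroethoxy)phosphoryl]propanoate F13. Still–Gennari olefination of F13 with acetaldehyde (KN(SiMe3)2, 18-crown-6, THF, −78 °C) gives the Z enoate 40.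

## Further compounds

F1 | step 4 | (3E)-4-[(2S,5S)-2,5-diphenylpyrrolidin-1-yl]but-3-en-2-one | CC(=O)/C=C/N1[C@H](c2ccccc2)CC[C@H]1c1ccccc1
F2 | step 4 | (2S,5S)-1-[(1E)-3-{[tert-butyl(dimethyl)silyl]oxy}buta-1,3-dien-1-yl]-2,5-diphenylpyrrolidine | C=C(O[Si](C)(C)C(C)(C)C)/C=C/N1[C@H](c2ccccc2)CC[C@H]1c1ccccc1
F3 | step 4 | ethyl (1S,5S,6R)-3-{[tert-butyl(dimethyl)silyl]oxy}-5-[(2S,5S)-2,5-diphenylpyrrolidin-1-yl]-6-formyl-6-methylcyclohex-3-ene-1-carboxylate | CCOC(=O)[C@H]1CC(O[Si](C)(C)C(C)(C)C)=C[C@H](N2[C@H](c3ccccc3)CC[C@H]2c2ccccc2)[C@]1(C)C=O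
F4 | step 14 | methyl (2E)-3-{(1R,2S)-2-[(1R)-1-hydroxy-3-methylbut-3-en-1-yl]-1,3,3-trimethylcyclohexyl}prop-2-enoate | COC(=O)/C=C/[C@@]1(C)CCCC(C)(C)[C@@H]1[C@H](O)CC(C)=C
F5 | step 14 | methyl (2E)-3-[(1R,2S)-1,3,3-trimethyl-2-(3-methylbut-3-enoyl)cyclohexyl]prop-2-enoate | COC(=O)/C=C/[C@@]1(C)CCCC(C)(C)[C@@H]1C(=O)CC(C)=C
F6 | step 17 | 6α-[(tert-butyldimethylsilyl)oxy]-8α,12-epoxy-13,14,15,16-tetranorlabdan-12-one | O=C1C[C@@H]2[C@@]3(C)CCCC(C)(C)[C@@H]3[C@@H](O[Si](C)(C)C(C)(C)C)C[C@@]2(C)O1
F7 | step 17 | N-methoxy-N-methyl-6α-[(tert-butyldimethylsilyl)oxy]-8α-hydroxy-13,14,15,16-tetranorlabdan-12-amide | CON(C)C(=O)C[C@@H]1[C@@]2(C)CCCC(C)(C)[C@@H]2[C@@H](O[Si](C)(C)C(C)(C)C)C[C@@]1(C)O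
F8 | step 17 | N-methoxy-N-methyl-6α-[(tert-butyldimethylsilyl)oxy]-8α-[(triethylsilyl)oxy]-13,14,15,16-tetranorlabdan-12-amide | CON(C)C(=O)C[C@@H]1[C@@]2(C)CCCC(C)(C)[C@@H]2[C@@H](O[Si](C)(C)C(C)(C)C)C[C@@]1(C)O[Si](CC)(CC)CC
F9 | step 12 | (1S,2S)-2-(1,3-dioxolan-2-yl)-2,6,6-trimethylcyclohexane-1-carbaldehyde | O=C[C@H]1C(C)(C)CCC[C@]1(C)C2OCCO2
F10 | step 12 | (1S)-1-[(1S,2S)-2-(1,3-dioxolan-2-yl)-2,6,6-trimethylcyclohexyl]-3-methylbut-3-en-1-ol | C=C(C)C[C@H](O)[C@H]1C(C)(C)CCC[C@]1(C)C2OCCO2
F11 | step 12 | tert-butyl({(1S)-1-[(1S,2S)-2-(1,3-dioxolan-2-yl)-2,6,6-trimethylcyclohexyl]-3-methylbut-3-en-1-yl}oxy)dimethylsilane | C=C(C)C[C@H](O[Si](C)(C)C(C)(C)C)[C@H]1C(C)(C)CCC[C@]1(C)C2OCCO2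
F12 | step 12 | (1S,2S)-2-{(1S)-1-[(tert-butyldimethylsilyl)oxy]-3-methylbut-3-en-1-yl}-1,3,3-trimethylcyclohexane-1-carbaldehyde | C=C(C)C[C@H](O[Si](C)(C)C(C)(C)C)[C@H]1C(C)(C)CCC[C@]1(C)C=O
F13 | step 23 | (12E)-8α-hydroxylabda-12,14-dien-6α-yl 2-[bis(2,2,2-trifluoroethoxy)phosphoryl]propanoate | C=C/C(C)=C/C[C@@H]1[C@@]2(C)CCCC(C)(C)[C@@H]2[C@@H](OC(=O)C(C)P(=O)(OCC(F)(F)F)OCC(F)(F)F)C[C@@]1(C)O
A1 | alternative 1 | (2E,8Z,10E)-3,7,7-trimethyl-9-[(triisopropylsilyl)oxy]dodeca-2,8,10-trienal | O=C/C=C(\C)CCCC(C)(C)/C=C(O[Si](C(C)C)(C(C)C)C(C)C)/C=C/C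
A2 | alternative 1 | 6-(triisopropylsilyloxy)drim-6-en-11-al (5α-H, 8β-methyl, 9β-formyl, 10β-methyl) | O=C[C@@H]1[C@@]2(C)CCCC(C)(C)[C@@H]2C(O[Si](C(C)C)(C(C)C)C(C)C)=C[C@@H]1C
A3 | alternative 2 | methyl (2E,4R,6S)-4-hydroxy-6-[(4-methoxybenzyl)oxy]-4-methyl-6-[(1S)-2,6,6-trimethylcyclohex-2-en-1-yl]hex-2-enoate | COC(=O)/C=C/[C@](C)(O)C[C@H](OCc1ccc(OC)cc1)[C@@H]1C(C)=CCCC1(C)C
A4 | alternative 2 | methyl 8α-hydroxy-6α-(4-methoxybenzyloxy)-13,14,15,16-tetranorlabdan-12-oate | COC(=O)C[C@@H]1[C@@]2(C)CCCC(C)(C)[C@@H]2[C@@H](OCc3ccc(OC)cc3)C[C@@]1(C)O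
A5 | alternative 3 | 1-[3α-(tert-butyldimethylsilyloxy)-1α-hydroxy-4,4,7aβ-trimethyl-3aα-H-octahydro-1H-inden-1β-yl]ethan-1-one (trans-fused; the acetyl group holds C8 and C17) | CC(=O)[C@@]1(O)C[C@H](O[Si](C)(C)C(C)(C)C)[C@H]2C(C)(C)CCC[C@]12C
A6 | alternative 3 | 6α-(tert-butyldimethylsilyloxy)-8α-hydroxy-11-nordriman-9-one | O=C1[C@@]2(C)CCCC(C)(C)[C@@H]2[C@@H](O[Si](C)(C)C(C)(C)C)C[C@@]1(C)O
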